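## The problem

The target is an 8–5′ neolignan: a trans-2-aryl-3-methyl-2,3-dihydro-1-benzofuran of (2S,3S) configuration. It carries OMe at C7, an (E)-propenyl group at C5 and a 3-hydroxy-4,5-dimethoxyphenyl ring at C2. Two arylpropane halves are joined by the C3–C3a bond and the O1–C2 bond, so the furan ring and both stereocentres arise at the junction of the halves. The trans relationship is the thermodynamic one; the real problem is the absolute configuration.

C2 is a 4′-alkoxybenzylic ether carbon that can ionise and re-close, so C3 can dictate C2. C3 is a benzylic methine with no heteroatom and cannot be corrected once set, so C3 is the centre that needs absolute control. The feature that makes the key step possible is this: when C2 is at the ketone oxidation level, the C3–H bond is both benzylic (to the C3a–C7a ring) and α to an aryl ketone. C3 then epimerises freely and a racemate can be funnelled into one configuration.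

The free phenol of the pendant ring is meta to C2, so the biomimetic p-quinone methide logic does not apply to this ring as it stands. The propenyl group sits on an electron-rich ring and is of the isoeugenol type. It will not survive strong acid, oxidants or hydrogenation over heterogeneous catalysts, so it should arrive last.

## Retrosynthesis

**13 ⇒ 12 (C5–propenyl bond).** The aryl–alkenyl bond is cut first, back to aryl chloride 12. The alternatives are to carry the propenyl group through the route, which exposes it to the acid of the ring closure, or to build it from an aldehyde by olefination, which leaves an E/Z question. A chloride is inert to every earlier step, and the E geometry comes from the boron reagent. The forward reaction is a Suzuki–Miyaura coupling on an electron-rich aryl chloride in the presence of a free phenol.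

**12 ⇒ 10 via 11 (O1–C2 bond).** The benzylic C–O bond is cut, not the aryl C7a–O bond. Cutting C7a–O would need a 1,2-dihalo-3-methoxyarene and a retentive etherification. With the O1–C2 cut the ring oxygen is already present in a guaiacol building block, and C2 is a 4′-methoxybenzylic carbon whose cation is captured by the ortho phenol. That closure is trans-selective under control of C3, so the carbinol configuration of 10 need not be preserved. Only C3 remains as a stereochemical problem. The forward reaction is acid removal of both MOM groups (triol 11) and cyclodehydration without touching C3.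

**10 ⇒ 8 (carbinol to ketone).** Raising C1 of 10 to the ketone makes the future C3 configurationally labile. Racemic 8 equilibrates through enolate 9 while a chiral ruthenium hydride reduces one enantiomer. This sets C3 absolutely in one operation from a precursor with no defined stereocentre. The forward reaction needs racemisation faster than reduction of the mismatched enantiomer, matched catalyst and Felkin–Anh control, and tolerance of the aryl chloride.

**8 ⇒ 7 + 3 (C3–C3a bond).** The bond between the methine and the guaiacol ring is cut to propiophenone 7 and aryl bromide 3, joined by Pd-catalysed ketone α-arylation. A C2–C3 cut (addition of a benzylic organometallic to an aldehyde) would form two stereocentres without control. A C2–aryl cut would need a 2-arylpropanal that is itself labile. The forward reaction must select C–Br over C–Cl, and the new stereocentre is deliberately left racemic.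

**7 ⇒ 4 and 3 ⇒ 1.** Ketone 7 comes from 3-hydroxy-4,5-dimethoxybenzaldehyde 4 by MOM protection (5), ethyl Grignard addition (6) and oxidation. Bromide 3 comes from 4-chloro-2-methoxyphenol 1 by bromination ortho to the hydroxyl (2) and MOM protection. The MOM groups withstand the alkoxide bases of steps 6 and 7 and leave together in step 8.

## Roads not taken

**Alternative 1:** the most obvious route cuts C3–C3a and O1–C2 at once by biomimetic oxidative radical cross-coupling. Isoeugenol A1 and the 4-hydroxy-propenylarene A2 would be coupled (Ag2O or peroxidase/H2O2) to the trans cross-dimer A3. O-Methylation of the 4′-hydroxyl and MOM removal would follow. The chosen plan is better for three reasons: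
- The target's free hydroxyl is meta to C2, so the partner must carry a para-hydroxyl that is methylated afterwards, which adds steps.
- The radical coupling is unselective between cross- and homo-coupling and between 8–5′, 8–O–4′ and 8–8′ modes.
- Free radical coupling outside an enzyme pocket has no absolute control, so A3 would be racemic and need resolution.

**Alternative 2:** cut C3–C3a by carbene C–H insertion. A chiral Rh(II) carboxylate would convert aryldiazoacetate A4 by intramolecular 1,5-insertion into the benzylic ether C–H to the cis-3-carboxylate A5. The chosen plan is better because A5 carries an ester where the target has a methyl group. The cis kinetic product must be epimerised at C3, and the ester must be taken down to CH3 in three further steps. The diazo precursor also needs its own multi-step assembly. The route is longer and its stereocentre has to be corrected after the key step.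

**Alternative 3:** cut C3–C3a and O1–C2 by a Pd-catalysed (3+2) oxyarylation (Larock-type heteroannulation). o-Iodophenol A6 and (E)-propenylarene A7 would react by syn-carbopalladation and C–O bond formation to give the trans-dihydrobenzofuran A8 in one step. This is the shortest construction. It is not chosen because enantiofacial control in intermolecular carbopalladation of an acyclic 1,2-disubstituted styrene has no dependable solution. β-Hydride elimination to Heck products and the regiochemistry of insertion also compete. A8 would be obtained as the racemate, and the aryl partner still needs a chloride handle because a propenyl group on A6 would react with itself.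

Key step: step 7

Remark: the SMILES is read as the (2S,3S)-trans-dihydrobenzofuran with an (E)-propenyl group; phenols 1 and 4 are taken as catalogue compounds.

## Steps

Step 1
Reactants: 1 4-chloro-2-methoxyphenol
Product: 2 2-bromo-4-chloro-6-methoxyphenol
Conditions: NBS (1.05 equiv), i-Pr2NH (10 mol%), CH2Cl2, 0 °C
Reagents that add atoms: N-bromosuccinimide, O=C1CCC(=O)N1Br
Why: Electrophilic aromatic bromination; the free hydroxyl is the strongest director and its para position is blocked by chlorine, so bromine should enter the one open ortho position, which amine-mediated NBS conditions favour further.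

Step 2
Reactants: 2 2-bromo-4-chloro-6-methoxyphenol
Product: 3 1-bromo-5-chloro-3-methoxy-2-(methoxymethoxy)benzene
Conditions: NaH, MOMCl, DMF, 0 °C to rt
Reagents that add atoms: chloromethyl methyl ether, COCCl
Why: Williamson-type O-alkylation of the phenoxide; the MOM acetal tolerates the alkoxide bases of steps 6 and 7 and leaves with acid in step 8.

Step 3
Reactants: 4 3-hydroxy-4,5-dimethoxybenzaldehyde
Product: 5 3,4-dimethoxy-5-(methoxymethoxy)benzaldehyde
Conditions: NaH, MOMCl, DMF, 0 °C to rt
Reagents that add atoms: chloromethyl methyl ether, COCCl
Why: Williamson-type O-alkylation of a phenoxide next to a non-enolisable aldehyde; it marks the one oxygen that must end as the free phenol.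

Step 4
Reactants: 5 3,4-dimethoxy-5-(methoxymethoxy)benzaldehyde
Product: 6 rac-1-[3,4-dimethoxy-5-(methoxymethoxy)phenyl]propan-1-ol
Conditions: EtMgBr (1.2 equiv), THF, 0 °C; aqueous work-up
Reagents that add atoms: ethylmagnesium bromide, CC[Mg]Br
Why: Grignard addition to an aromatic aldehyde; the new stereocentre is left uncontrolled because it is oxidised away in step 5.

Step 5
Reactants: 6 rac-1-[3,4-dimethoxy-5-(methoxymethoxy)phenyl]propan-1-ol
Product: 7 1-[3,4-dimethoxy-5-(methoxymethoxy)phenyl]propan-1-one
Conditions: activated MnO2, CH2Cl2, rt
Reagents that add atoms: none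
Why: Selective oxidation of an electron-rich benzylic alcohol by manganese dioxide under neutral conditions that leave the MOM acetal intact.

Step 6
Reactants: 7 1-[3,4-dimethoxy-5-(methoxymethoxy)phenyl]propan-1-one; 3 1-bromo-5-chloro-3-methoxy-2-(methoxymethoxy)benzene
Product: 8 rac-2-[5-chloro-3-methoxy-2-(methoxymethoxy)phenyl]-1-[3,4-dimethoxy-5-(methoxymethoxy)phenyl]propan-1-one
Conditions: Pd2(dba)3 (1 mol%), Xantphos (2.4 mol%), NaOt-Bu (1.3 equiv), toluene, 80 °C
Reagents that add atoms: none
Why: Pd-catalysed ketone α-arylation; with a bis-phosphine ligand oxidative addition should occur at C–Br and leave C–Cl alone, and the tertiary α-aryl ketone rests as its enolate, which prevents a second arylation; the new stereocentre is deliberately racemic.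

Step 7
Reactants: 8 rac-2-[5-chloro-3-methoxy-2-(methoxymethoxy)phenyl]-1-[3,4-dimethoxy-5-(methoxymethoxy)phenyl]propan-1-one
Product: 10 (1S,2S)-2-[5-chloro-3-methoxy-2-(methoxymethoxy)phenyl]-1-[3,4-dimethoxy-5-(methoxymethoxy)phenyl]propan-1-ol, via potassium enolate 9 (not isolated)
Conditions: trans-RuCl2[(R)-xylbinap][(R)-daipen] (1 mol%), KOt-Bu (0.3 equiv), H2 (10 atm), i-PrOH/toluene, 25 °C
Reagents that add atoms: none
Why: KOt-Bu should interconvert (R)- and (S)-8 through the achiral enolate 9, because the C2–H bond is both benzylic and α to an aryl ketone. The ruthenium hydride with its diamine N–H transfers hydride and proton to the carbonyl in an outer-sphere six-membered transition state, and the (R)-XylBINAP/(R)-DAIPEN pocket should expose the face that gives the (1S)-carbinol, as this catalyst family does for aryl alkyl ketones. That face is the Felkin–Anh face only in (S)-8 (α-aryl group anti to the incoming hydride, hydride passing the α-hydrogen), so (S)-8 should be reduced faster while (R)-8 returns to the pool by enolisation. The closest known reaction type is the Noyori asymmetric hydrogenation of configurationally labile α-substituted ketones under dynamic kinetic resolution, which has close precedent for 2-arylpropiophenones with ortho-substituted α-aryl groups. No ring is closed in this step. C1 is set by the catalyst and C2 by the matched pairing of catalyst and Felkin–Anh control acting on a racemising centre; only C2 is carried into the target, as C3. The step needs racemisation to outrun reduction of the mismatched enantiomer, which the doubly activated α-C–H and the alkoxide base should secure, and it needs carbonyl reduction without touching the aryl chloride, which this catalyst class does not activate. Any minor anti diastereomer carries the opposite C2 configuration and is removed by chromatography or crystallisation here, before step 8 erases the C1 label.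

Step 8
Reactants: 10 (1S,2S)-2-[5-chloro-3-methoxy-2-(methoxymethoxy)phenyl]-1-[3,4-dimethoxy-5-(methoxymethoxy)phenyl]propan-1-ol
Product: 12 5-[(2S,3S)-5-chloro-7-methoxy-3-methyl-2,3-dihydro-1-benzofuran-2-yl]-2,3-dimethoxyphenol, via triol 11 (not isolated)
Conditions: 4 M aq. HCl/THF (1:3), 45 °C; then TsOH·H2O (5 mol%), CH2Cl2, rt
Reagents that add atoms: none
Why: Acid hydrolysis of both aryl MOM acetals should give triol 11, whose 4-methoxybenzylic hydroxyl ionises and is captured 5-exo by the ortho phenol (acid-mediated cyclodehydration). C2 should be set trans to the C3 methyl group because the cation reacts through the conformer with C3–H in the plane of the aryl ring (minimal allylic 1,3-strain), and any cis isomer can re-ionise to the more stable trans form. C3 has no ionisable bond and should keep its configuration.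

Step 9
Reactants: 12 5-[(2S,3S)-5-chloro-7-methoxy-3-methyl-2,3-dihydro-1-benzofuran-2-yl]-2,3-dimethoxyphenol
Product: 13 2,3-dimethoxy-5-[(2S,3S)-7-methoxy-3-methyl-5-[(E)-prop-1-en-1-yl]-2,3-dihydro-1-benzofuran-2-yl]phenol
Conditions: (E)-propenyl-Bpin (1.5 equiv), Pd(OAc)2 (2 mol%), SPhos (4 mol%), K3PO4 (3 equiv), 1,4-dioxane/H2O (5:1), 90 °C, degassed
Reagents that add atoms: (E)-prop-1-enylboronic acid pinacol ester, C/C=C/B1OC(C)(C)C(C)(C)O1
Why: Suzuki–Miyaura coupling of an electron-rich aryl chloride with a dialkylbiarylphosphine ligand; transmetalation and reductive elimination retain the alkene geometry, the phenol is carried as its phenoxide, and neither stereocentre is involved.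

## Compound list

1 | 4-chloro-2-methoxyphenol | COc1cc(Cl)ccc1O | starting material
2 | 2-bromo-4-chloro-6-methoxyphenol | COc1cc(Cl)cc(Br)c1O | intermediate
3 | 1-bromo-5-chloro-3-methoxy-2-(methoxymethoxy)benzene | COCOc1c(Br)cc(Cl)cc1OC | intermediate
4 | 3-hydroxy-4,5-dimethoxybenzaldehyde | COc1cc(C=O)cc(O)c1OC | starting material
5 | 3,4-dimethoxy-5-(methoxymethoxy)benzaldehyde | COCOc1cc(C=O)cc(OC)c1OC | intermediate
6 | rac-1-[3,4-dimethoxy-5-(methoxymethoxy)phenyl]propan-1-ol (racemate, centre not specified) | CCC(O)c1cc(OCOC)c(OC)c(OC)c1 | intermediate
7 | 1-[3,4-dimethoxy-5-(methoxymethoxy)phenyl]propan-1-one | CCC(=O)c1cc(OCOC)c(OC)c(OC)c1 | intermediate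
8 | rac-2-[5-chloro-3-methoxy-2-(methoxymethoxy)phenyl]-1-[3,4-dimethoxy-5-(methoxymethoxy)phenyl]propan-1-one (racemate, centre not specified) | CC(C(=O)c1cc(OCOC)c(OC)c(OC)c1)c1cc(Cl)cc(OC)c1OCOC | intermediate
9 | potassium enolate of 8, either geometry (not isolated) | CC(=C([O-])c1cc(OCOC)c(OC)c(OC)c1)c1cc(Cl)cc(OC)c1OCOC.[K+] | intermediate
10 | (1S,2S)-2-[5-chloro-3-methoxy-2-(methoxymethoxy)phenyl]-1-[3,4-dimethoxy-5-(methoxymethoxy)phenyl]propan-1-ol | C[C@H]([C@H](O)c1cc(OCOC)c(OC)c(OC)c1)c1cc(Cl)cc(OC)c1OCOC | intermediate
11 | 4-chloro-2-[(1S,2S)-1-hydroxy-1-(3-hydroxy-4,5-dimethoxyphenyl)propan-2-yl]-6-methoxyphenol (not isolated) | C[C@H]([C@H](O)c1cc(O)c(OC)c(OC)c1)c1cc(Cl)cc(OC)c1O | intermediate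
12 | 5-[(2S,3S)-5-chloro-7-methoxy-3-methyl-2,3-dihydro-1-benzofuran-2-yl]-2,3-dimethoxyphenol | Clc1cc(OC)c2c(c1)[C@H](C)[C@@H](c1cc(O)c(OC)c(OC)c1)O2 | intermediate
13 | 2,3-dimethoxy-5-[(2S,3S)-7-methoxy-3-methyl-5-[(E)-prop-1-en-1-yl]-2,3-dihydro-1-benzofuran-2-yl]phenol | C/C=C/c1cc(OC)c2c(c1)[C@H](C)[C@@H](c1cc(O)c(OC)c(OC)c1)O2 | target

## Step count and risks

Total step count: 9. Longest linear sequence: 7 (steps 3 to 9, from 4 to 13); the two-step branch from 1 to 3 joins at step 6.

**Step 7 (key step).** Stereoconvergence may be incomplete. This would happen if enolisation is slower than reduction of the mismatched enantiomer, or if the twisted ortho-alkoxyaryl group weakens the Felkin–Anh preference. The anti alcohol that forms then carries the opposite C2 configuration and lowers the optical purity of everything downstream. Slow hydrogenation of the hindered ketone is the second concern.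

The fallback fixes the configuration in the C–C bond-forming event instead. It sets out from 7 and 3 and returns at 10.
- 7 is brominated through its lithium enolate (LiHMDS, then NBS, THF, −78 °C) to racemic 2-bromo-1-[3,4-dimethoxy-5-(methoxymethoxy)phenyl]propan-1-one F1.
- 3 is converted by bromine–magnesium exchange (i-PrMgCl·LiCl) and ZnI2 into [5-chloro-3-methoxy-2-(methoxymethoxy)phenyl]zinc iodide F2.
- A nickel/pybox-catalysed stereoconvergent Negishi arylation of the racemic bromide (NiCl2·glyme, chiral pybox, glyme/THF, −30 °C) is a known enantioselective entry to α-aryl propiophenones. It should give (2S)-2-[5-chloro-3-methoxy-2-(methoxymethoxy)phenyl]-1-[3,4-dimethoxy-5-(methoxymethoxy)phenyl]propan-1-one F3.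
- F3 is reduced at once under non-basic conditions (NaBH4, CeCl3, MeOH, −78 °C) to 10 together with its (1R,2S) C1 epimer F4. Both alcohols have the same C2 configuration and converge in step 8.

**Step 8.** The benzylic cation may lose the C3 proton (E1) to an α-methylstilbene that re-protonates without stereocontrol, or undergo a 1,2-hydride shift; either erodes the C3 configuration. Intermolecular Friedel–Crafts alkylation of the electron-rich rings and capture of released formaldehyde are further losses. Incomplete trans selection is possible if re-ionisation of a cis isomer is slow.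

The fallback closes the other C–O bond (C7a–O) by a copper-catalysed Ullmann etherification. This never activates the benzylic carbon and proceeds with retention. It sets out from 7 and returns at 12.
- α-Arylation of 7 at the C–I bond of 2-bromo-5-chloro-1-iodo-3-methoxybenzene F5 (a separately sourced building block) under the conditions of step 6 gives rac-2-(2-bromo-5-chloro-3-methoxyphenyl)-1-[3,4-dimethoxy-5-(methoxymethoxy)phenyl]propan-1-one F6.
- The hydrogenation of step 7 gives the (1S,2S)-bromo alcohol F7.
- CuI/1,10-phenanthroline, Cs2CO3, toluene, 110 °C closes the ring to (2S,3S)-5-chloro-2-[3,4-dimethoxy-5-(methoxymethoxy)phenyl]-7-methoxy-3-methyl-2,3-dihydro-1-benzofuran F8. The product is trans because the syn alcohol reacts with retention.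
- HCl in MeOH at rt removes the single MOM group to give 12. The ring ether oxygen is far less basic than a benzylic hydroxyl, so ionisation at C2 should be much slower at this stage.

**Step 6.** Oxidative addition may be slow at the ortho-alkoxy-substituted C–Br bond. Competing hydrodebromination, or partial insertion into C–Cl at the temperature needed, would lower the yield. The fallback reverses the polarity of the C3–C3a bond formation. It sets out from 7 and 3 and returns at 8. The α-bromoketone F1 and the arylzinc iodide F2, prepared as described for step 7, are coupled with an achiral nickel catalyst (NiCl2·glyme, 2,2′-bipyridine, THF/DMA, rt) to racemic 8.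

**Step 9.** Oxidative addition into the electron-rich C–Cl bond may be slow enough for protodeboronation of the alkenylboronate to compete. Palladium hydride species may also erode the alkene geometry or move the double bond. The fallback separates C–C bond formation from control of the alkene geometry. It sets out from 12 and returns at 13. Suzuki–Miyaura allylation with allyl-Bpin (Pd(OAc)2, SPhos, K3PO4, dioxane/H2O) gives 5-[(2S,3S)-7-methoxy-3-methyl-5-(prop-2-en-1-yl)-2,3-dihydro-1-benzofuran-2-yl]-2,3-dimethoxyphenol F9. Ruthenium hydride-catalysed isomerisation (RuHCl(CO)(PPh3)3, toluene, 80 °C) then moves the double bond into conjugation under thermodynamic control, which favours the (E)-propenyl compound 13.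

## Further compounds

F1 | step 7 | rac-2-bromo-1-[3,4-dimethoxy-5-(methoxymethoxy)phenyl]propan-1-one (racemate, centre not specified) | CC(Br)C(=O)c1cc(OCOC)c(OC)c(OC)c1
F2 | step 7 | [5-chloro-3-methoxy-2-(methoxymethoxy)phenyl]zinc iodide | COCOc1c([Zn]I)cc(Cl)cc1OC
F3 | step 7 | (2S)-2-[5-chloro-3-methoxy-2-(methoxymethoxy)phenyl]-1-[3,4-dimethoxy-5-(methoxymethoxy)phenyl]propan-1-one | C[C@H](C(=O)c1cc(OCOC)c(OC)c(OC)c1)c1cc(Cl)cc(OC)c1OCOC
F4 | step 7 | (1R,2S)-2-[5-chloro-3-methoxy-2-(methoxymethoxy)phenyl]-1-[3,4-dimethoxy-5-(methoxymethoxy)phenyl]propan-1-ol | C[C@H]([C@@H](O)c1cc(OCOC)c(OC)c(OC)c1)c1cc(Cl)cc(OC)c1OCOC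
F5 | step 8 | 2-bromo-5-chloro-1-iodo-3-methoxybenzene | COc1cc(Cl)cc(I)c1Br
F6 | step 8 | rac-2-(2-bromo-5-chloro-3-methoxyphenyl)-1-[3,4-dimethoxy-5-(methoxymethoxy)phenyl]propan-1-one (racemate, centre not specified) | CC(C(=O)c1cc(OCOC)c(OC)c(OC)c1)c1cc(Cl)cc(OC)c1Br
F7 | step 8 | (1S,2S)-2-(2-bromo-5-chloro-3-methoxyphenyl)-1-[3,4-dimethoxy-5-(methoxymethoxy)phenyl]propan-1-ol | C[C@H]([C@H](O)c1cc(OCOC)c(OC)c(OC)c1)c1cc(Cl)cc(OC)c1Br
F8 | step 8 | (2S,3S)-5-chloro-2-[3,4-dimethoxy-5-(methoxymethoxy)phenyl]-7-methoxy-3-methyl-2,3-dihydro-1-benzofuran | Clc1cc(OC)c2c(c1)[C@H](C)[C@@H](c1cc(OCOC)c(OC)c(OC)c1)O2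
F0 | step 6 | none | none
F9 | step 9 | 5-[(2S,3S)-7-methoxy-3-methyl-5-(prop-2-en-1-yl)-2,3-dihydro-1-benzofuran-2-yl]-2,3-dimethoxyphenol | C=CCc1cc(OC)c2c(c1)[C@H](C)[C@@H](c1cc(O)c(OC)c(OC)c1)O2
A1 | alternative 1 | isoeugenol, 2-methoxy-4-[(E)-prop-1-en-1-yl]phenol | C/C=C/c1ccc(O)c(OC)c1
A2 | alternative 1 | 2-methoxy-6-(methoxymethoxy)-4-[(E)-prop-1-en-1-yl]phenol | C/C=C/c1cc(OC)c(O)c(OCOC)c1
A3 | alternative 1 | rac-trans-2-methoxy-4-[7-methoxy-3-methyl-5-[(E)-prop-1-en-1-yl]-2,3-dihydro-1-benzofuran-2-yl]-6-(methoxymethoxy)phenol, (2S,3S) and (2R,3R) forms | C/C=C/c1cc(OC)c2c(c1)[C@H](C)[C@@H](c1cc(OC)c(O)c(OCOC)c1)O2.C/C=C/c1cc(OC)c2c(c1)[C@@H](C)[C@H](c1cc(OC)c(O)c(OCOC)c1)O2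
A4 | alternative 2 | methyl 2-[5-chloro-2-[[3,4-dimethoxy-5-(methoxymethoxy)phenyl]methoxy]-3-methoxyphenyl]-2-diazoacetate | COC(=O)C(=[N+]=[N-])c1cc(Cl)cc(OC)c1OCc1cc(OCOC)c(OC)c(OC)c1
A5 | alternative 2 | methyl (2S,3R)-5-chloro-2-[3,4-dimethoxy-5-(methoxymethoxy)phenyl]-7-methoxy-2,3-dihydro-1-benzofuran-3-carboxylate (cis) | Clc1cc(OC)c2c(c1)[C@@H](C(=O)OC)[C@@H](c1cc(OCOC)c(OC)c(OC)c1)O2
A6 | alternative 3 | 4-chloro-2-iodo-6-methoxyphenol | COc1cc(Cl)cc(I)c1O
A7 | alternative 3 | 1,2-dimethoxy-3-(methoxymethoxy)-5-[(E)-prop-1-en-1-yl]benzene | C/C=C/c1cc(OC)c(OC)c(OCOC)c1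
A8 | alternative 3 | rac-trans-5-chloro-2-[3,4-dimethoxy-5-(methoxymethoxy)phenyl]-7-methoxy-3-methyl-2,3-dihydro-1-benzofuran, (2S,3S) and (2R,3R) forms | Clc1cc(OC)c2c(c1)[C@H](C)[C@@H](c1cc(OCOC)c(OC)c(OC)c1)O2.Clc1cc(OC)c2c(c1)[C@@H](C)[C@H](c1cc(OCOC)c(OC)c(OC)c1)O2
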